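**Retrosynthetic overview**

1. The target is read as epiafzelechin-(4β→8)-catechin: upper unit (rings A, B, C) 2R,3R,4R with a 4-hydroxyphenyl ring B, lower unit (rings D, E, F) 2R,3S. The last skeletal bond is O1–C2 of ring C, closed by Mitsunobu inversion of a 1,2-anti diol that comes from a C2 aryl ketone.
2. Key disconnection: O1, C8a, C4a and C4 of the upper unit are an ortho-quinone methide heterodiene on ring A, with the methide carbon C4 carrying C8 of the lower unit. C2–C3 with the C3 oxygen is benzyloxyketene. Their formal [4+2] annulation makes C3–C4 and O1–C2 and gives ring C as a 3,4-trans lactone.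
3. The quinone methide precursor is a phenol sulfone. It comes from the benzhydrol formed by adding 8-lithio-penta-O-benzylcatechin to 2-allyloxy-4,6-bis(benzyloxy)benzaldehyde (the C4–C8 bond).
4. Ring order: rings D, E, F come intact from (+)-catechin, and rings A and B come preformed. Ring C is made as a lactone (step 8), opened (step 9) and closed again as the pyran (step 12).

Key step: step 8

Assumption: O-benzoylquinidine is taken to direct attack to the methide face that gives 4R. This sense is inferred by analogy; if the first run gives the 4S series, its pseudoenantiomer O-benzoylquinine takes its place with nothing else changed.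

Abbreviation used in names: PBC-8-yl = (2R,3S)-3,5,7-tris(benzyloxy)-2-[3,4-bis(benzyloxy)phenyl]chroman-8-yl. Flavan locants of the upper unit (O1, C2, C3, C4) are kept when discussing open-chain and lactone intermediates.

**Step 1**
Reactants: 1 (+)-catechin
Product: 2 (2R,3S)-5,7-bis(benzyloxy)-2-[3,4-bis(benzyloxy)phenyl]chroman-3-ol
Conditions: BnBr (4.4 equiv), K2CO3, DMF, 0 °C to rt
Reagents that add atoms: benzyl bromide, BrCc1ccccc1
Why: Williamson etherification with a carbonate base alkylates only the four phenols and leaves the far less acidic secondary 3-OH and both stereocentres untouched.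

**Step 2**
Reactants: 2 (2R,3S)-5,7-bis(benzyloxy)-2-[3,4-bis(benzyloxy)phenyl]chroman-3-ol
Product: 3 (2R,3S)-8-bromo-5,7-bis(benzyloxy)-2-[3,4-bis(benzyloxy)phenyl]chroman-3-ol
Conditions: NBS (1.0 equiv), CH2Cl2, −78 °C to rt
Reagents that add atoms: N-bromosuccinimide, O=C1CCC(=O)N1Br
Why: Electrophilic aromatic bromination of the phloroglucinol-type ring D of 5,7-di-O-benzyl flavan-3-ols goes to C8 in preference to C6, and one equivalent at low temperature should stop at the monobromide.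

**Step 3**
Reactants: 3 (2R,3S)-8-bromo-5,7-bis(benzyloxy)-2-[3,4-bis(benzyloxy)phenyl]chroman-3-ol
Product: 4 (2R,3S)-8-bromo-3,5,7-tris(benzyloxy)-2-[3,4-bis(benzyloxy)phenyl]chromane
Conditions: NaH, BnBr, Bu4NI (cat.), DMF, 0 °C to rt
Reagents that add atoms: benzyl bromide, BrCc1ccccc1
Why: Williamson etherification of the C3 alkoxide, with the aryl bromide and the C2 and C3 configurations inert to these conditions.

**Step 4**
Reactants: 5 3,5-bis(benzyloxy)phenol
Product: 6 2-hydroxy-4,6-bis(benzyloxy)benzaldehyde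
Conditions: MgCl2, Et3N, (CH2O)n, MeCN, reflux; then 1 M HCl
Reagents that add atoms: paraformaldehyde (formaldehyde), C=O
Why: Casiraghi–Skattebøl ortho-formylation, in which the magnesium phenoxide delivers formaldehyde only ortho to the OH (the two ortho positions are equivalent) and a second formaldehyde oxidises the hydroxymethyl intermediate to the aldehyde.

**Step 5**
Reactants: 6 2-hydroxy-4,6-bis(benzyloxy)benzaldehyde
Product: 7 2-(allyloxy)-4,6-bis(benzyloxy)benzaldehyde
Conditions: allyl bromide, K2CO3, DMF, 50 °C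
Reagents that add atoms: allyl bromide, C=CCBr
Why: Williamson allylation masks the phenol with a group that is inert to the aryllithium and is later removed by zerovalent palladium without base or hydrogen.

**Step 6**
Reactants: 4 (2R,3S)-8-bromo-3,5,7-tris(benzyloxy)-2-[3,4-bis(benzyloxy)phenyl]chromane; 7 2-(allyloxy)-4,6-bis(benzyloxy)benzaldehyde
Product: 9 [2-(allyloxy)-4,6-bis(benzyloxy)phenyl](PBC-8-yl)methanol as both carbinol epimers, via aryllithium 8 (not isolated)
Conditions: n-BuLi (1.05 equiv), THF, −78 °C, 20 min; then 7 (1.3 equiv), −78 to −40 °C; H2O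
Reagents that add atoms: none
Why: Bromine–lithium exchange at −78 °C is faster than any attack on the benzyl ethers, and the doubly ortho-oxygenated aryllithium then adds 1,2 to the aldehyde; the new carbinol centre forms as both epimers, which does not matter because it becomes trigonal in step 8.

**Step 7**
Reactants: 9 [2-(allyloxy)-4,6-bis(benzyloxy)phenyl](PBC-8-yl)methanol
Product: 11 3,5-bis(benzyloxy)-2-[(PBC-8-yl)(p-tolylsulfonyl)methyl]phenol as both epimers, via O-allyl sulfone 10 (not isolated)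
Conditions: p-TolSO2H (3.5 equiv), CH2Cl2, 0 °C, 30 min; then Pd(PPh3)4 (5 mol %), rt; water wash, no basic wash, no chromatography on basic media
Reagents that add atoms: p-toluenesulfinic acid, Cc1ccc(cc1)S(=O)O
Why: The sulfinic acid ionises the hexa-oxygenated benzhydrol and the sulfinate captures the diarylmethyl cation at sulfur (SN1 sulfone formation), after which Tsuji–Trost allyl transfer from the aryl allyl ether to the remaining sulfinic acid frees the phenol under acidic conditions in which the sulfone cannot eliminate.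

**Step 8**
Reactants: 11 3,5-bis(benzyloxy)-2-[(PBC-8-yl)(p-tolylsulfonyl)methyl]phenol; 12 benzyloxyacetyl chloride
Product: 16 (3R,4R)-3,5,7-tris(benzyloxy)-4-(PBC-8-yl)chroman-2-one (3,4-trans lactone), via ortho-quinone methide 13 (not isolated), via benzyloxyketene 14 (not isolated), via 3,4-cis lactone 15 (not isolated)
Conditions: Cs2CO3, toluene, rt, then filtration under argon; O-benzoylquinidine (20 mol %), iPr2NEt (2.5 equiv), 12 (2 equiv, slow addition), toluene, −78 to −25 °C; aq. NaHCO3 wash; then DBU (0.3 equiv), CH2Cl2, rt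
Reagents that add atoms: none
Why: Cs2CO3 deprotonates the phenol of 11 and the phenoxide expels sulfinate to give the push–pull quinone methide 13, which is freed from sulfinate and base by filtration so that no phenoxide is left to be O-acylated; iPr2NEt dehydrochlorinates 12 to ketene 14, and the quinuclidine nitrogen of O-benzoylquinidine adds to its carbonyl carbon to give a zwitterionic ammonium enolate. The enolate α-carbon adds to the methide carbon (C3–C4, Michael step, ring A re-aromatises to the phenoxide) and the phenoxide then attacks the acylammonium carbonyl (O1–C2, 6-exo-trig) and releases the catalyst, so ring C closes as the δ-lactone in a stepwise formal [4+2]. The closest known reactions are the cinchona-alkaloid ketene-enolate [4+2] annulations of isolable alkoxy-substituted 4-aryl ortho-quinone methides and of ortho-quinones, and the isothiourea Michael–lactonisations of quinone methides made in situ from sulfones of this kind. C3 is set first by the alkaloid, which leaves one enolate face open, and C4 by the way the methide carbon meets that face in the ion-paired transition state; because C3 is epimerisable, DBU then converts any 3,4-cis adduct 15 into the more stable trans lactone 16, so the selectivity that matters is the face of attack at C4. That face selectivity has to come from the catalyst, since the lower-unit stereocentres are four or more bonds from the methide carbon and ring D sits nearly perpendicular to the heterodiene; those centres do make the two C4 epimers diastereomers, so a minor epimer should be removable by chromatography. Chemoselectivity (C- over O-acylation, annulation over ketene dimerisation) rests on the preformed heterodiene, slow addition of 12 and low temperature.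

**Step 9**
Reactants: 16 (3R,4R)-3,5,7-tris(benzyloxy)-4-(PBC-8-yl)chroman-2-one
Product: 17 (2R,3R)-2-(benzyloxy)-3-[2,4-bis(benzyloxy)-6-hydroxyphenyl]-N-methoxy-N-methyl-3-(PBC-8-yl)propanamide
Conditions: MeNH(OMe)·HCl, AlMe3, CH2Cl2, 0 °C to rt; aq. potassium sodium tartrate
Reagents that add atoms: N,O-dimethylhydroxylamine hydrochloride, CNOC.Cl
Why: Weinreb aminolysis of the activated aryl lactone by the aluminium amide is a non-basic acyl substitution, so C3 is not enolised and ring C opens to the free phenol with both stereocentres kept.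

**Step 10**
Reactants: 17 (2R,3R)-2-(benzyloxy)-3-[2,4-bis(benzyloxy)-6-hydroxyphenyl]-N-methoxy-N-methyl-3-(PBC-8-yl)propanamide; 18 1-(benzyloxy)-4-bromobenzene
Product: 20 (2R,3R)-2-(benzyloxy)-1-[4-(benzyloxy)phenyl]-3-[2,4-bis(benzyloxy)-6-hydroxyphenyl]-3-(PBC-8-yl)propan-1-one, via Grignard reagent 19 (not isolated)
Conditions: 18, Mg, THF; then 17 (19 in 3.5-fold excess), THF, −20 to 0 °C; sat. aq. NH4Cl, 0 °C
Reagents that add atoms: none
Why: Weinreb ketone synthesis, in which one equivalent of the Grignard reagent deprotonates the phenol and a second adds to the amide to give a magnesium-chelated tetrahedral adduct that collapses to the ketone only on quench, the low basicity of the aryl Grignard sparing the C3 hydrogen.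

**Step 11**
Reactants: 20 (2R,3R)-2-(benzyloxy)-1-[4-(benzyloxy)phenyl]-3-[2,4-bis(benzyloxy)-6-hydroxyphenyl]-3-(PBC-8-yl)propan-1-one
Product: 21 (1S,2R,3R)-2-(benzyloxy)-1-[4-(benzyloxy)phenyl]-3-[2,4-bis(benzyloxy)-6-hydroxyphenyl]-3-(PBC-8-yl)propan-1-ol (1,2-anti)
Conditions: Zn(BH4)2, Et2O/CH2Cl2, −30 to 0 °C
Reagents that add atoms: none
Why: Chelation-controlled reduction (Cram chelate model): zinc bridges the ketone oxygen and the C3 benzyloxy oxygen and hydride enters from the side of the C3 hydrogen, away from the diarylmethyl group, which sets the new carbinol centre as 1S, anti to the benzyloxy group.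

**Step 12**
Reactants: 21 (1S,2R,3R)-2-(benzyloxy)-1-[4-(benzyloxy)phenyl]-3-[2,4-bis(benzyloxy)-6-hydroxyphenyl]-3-(PBC-8-yl)propan-1-ol
Product: 22 (2R,3R,4R)-3,5,7-tris(benzyloxy)-2-[4-(benzyloxy)phenyl]-4-(PBC-8-yl)chromane
Conditions: PPh3, DIAD, toluene/THF, 0 °C to rt, high dilution
Reagents that add atoms: none
Why: Intramolecular Mitsunobu etherification, in which the phenol displaces the benzylic oxyphosphonium in a 6-exo-tet SN2 closure with inversion, turning the 1,2-anti diol into the 2,3-cis flavan with C2 as R while C3 and C4 are untouched.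

**Step 13**
Reactants: 22 (2R,3R,4R)-3,5,7-tris(benzyloxy)-2-[4-(benzyloxy)phenyl]-4-(PBC-8-yl)chromane
Product: 23 gambiriin C as given, (2R,3R,4R)-2-(4-hydroxyphenyl)-4-[(2R,3S)-2-(3,4-dihydroxyphenyl)-3,5,7-trihydroxychroman-8-yl]chromane-3,5,7-triol
Conditions: H2 (1 atm), Pd(OH)2/C, THF/MeOH/H2O, rt; filtration, Sephadex LH-20
Reagents that add atoms: none
Why: Catalytic hydrogenolysis removes all nine benzyl ethers under neutral conditions that leave the pyran C2–O1 bonds, the C4–C8 bond and all five stereocentres intact.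

**Compound list**

1 | (+)-catechin | O[C@H]1Cc2c(O)cc(O)cc2O[C@@H]1c1ccc(O)c(O)c1 | starting material
2 | (2R,3S)-5,7-bis(benzyloxy)-2-[3,4-bis(benzyloxy)phenyl]chroman-3-ol | c1c(OCc2ccccc2)cc(OCc2ccccc2)c2c1O[C@H](c1ccc(OCc3ccccc3)c(OCc3ccccc3)c1)[C@@H](O)C2 | intermediate
3 | (2R,3S)-8-bromo-5,7-bis(benzyloxy)-2-[3,4-bis(benzyloxy)phenyl]chroman-3-ol | Brc1c(OCc2ccccc2)cc(OCc2ccccc2)c2c1O[C@H](c1ccc(OCc3ccccc3)c(OCc3ccccc3)c1)[C@@H](O)C2 | intermediate
4 | (2R,3S)-8-bromo-3,5,7-tris(benzyloxy)-2-[3,4-bis(benzyloxy)phenyl]chromane | Brc1c(OCc2ccccc2)cc(OCc2ccccc2)c2c1O[C@H](c1ccc(OCc3ccccc3)c(OCc3ccccc3)c1)[C@@H](OCc1ccccc1)C2 | intermediate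
5 | 3,5-bis(benzyloxy)phenol | Oc1cc(OCc2ccccc2)cc(OCc2ccccc2)c1 | starting material
6 | 2-hydroxy-4,6-bis(benzyloxy)benzaldehyde | O=Cc1c(O)cc(OCc2ccccc2)cc1OCc1ccccc1 | intermediate
7 | 2-(allyloxy)-4,6-bis(benzyloxy)benzaldehyde | O=Cc1c(OCC=C)cc(OCc2ccccc2)cc1OCc1ccccc1 | intermediate
8 | 8-lithio derivative of 4 (aryllithium) | [Li]c1c(OCc2ccccc2)cc(OCc2ccccc2)c2c1O[C@H](c1ccc(OCc3ccccc3)c(OCc3ccccc3)c1)[C@@H](OCc1ccccc1)C2 | intermediate
9 | [2-(allyloxy)-4,6-bis(benzyloxy)phenyl](PBC-8-yl)methanol, both carbinol epimers | OC(c1c(OCC=C)cc(OCc2ccccc2)cc1OCc1ccccc1)c1c(OCc2ccccc2)cc(OCc2ccccc2)c2c1O[C@H](c1ccc(OCc3ccccc3)c(OCc3ccccc3)c1)[C@@H](OCc1ccccc1)C2 | intermediate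
10 | 1-(allyloxy)-3,5-bis(benzyloxy)-2-[(PBC-8-yl)(p-tolylsulfonyl)methyl]benzene, both epimers | Cc1ccc(cc1)S(=O)(=O)C(c1c(OCC=C)cc(OCc2ccccc2)cc1OCc1ccccc1)c1c(OCc2ccccc2)cc(OCc2ccccc2)c2c1O[C@H](c1ccc(OCc3ccccc3)c(OCc3ccccc3)c1)[C@@H](OCc1ccccc1)C2 | intermediate
11 | 3,5-bis(benzyloxy)-2-[(PBC-8-yl)(p-tolylsulfonyl)methyl]phenol, both epimers at the sulfonyl-bearing carbon | Cc1ccc(cc1)S(=O)(=O)C(c1c(O)cc(OCc2ccccc2)cc1OCc1ccccc1)c1c(OCc2ccccc2)cc(OCc2ccccc2)c2c1O[C@H](c1ccc(OCc3ccccc3)c(OCc3ccccc3)c1)[C@@H](OCc1ccccc1)C2 | intermediate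
12 | benzyloxyacetyl chloride | O=C(Cl)COCc1ccccc1 | starting material
13 | 3,5-bis(benzyloxy)-6-[(PBC-8-yl)methylidene]cyclohexa-2,4-dien-1-one (ortho-quinone methide, double-bond geometry not fixed) | O=C1C=C(OCc2ccccc2)C=C(OCc2ccccc2)C1=Cc1c(OCc2ccccc2)cc(OCc2ccccc2)c2c1O[C@H](c1ccc(OCc3ccccc3)c(OCc3ccccc3)c1)[C@@H](OCc1ccccc1)C2 | intermediate
14 | benzyloxyketene | O=C=COCc1ccccc1 | intermediate
15 | (3S,4R)-3,5,7-tris(benzyloxy)-4-(PBC-8-yl)chroman-2-one (3,4-cis lactone) | O=C1Oc2cc(OCc3ccccc3)cc(OCc3ccccc3)c2[C@H](c2c(OCc3ccccc3)cc(OCc3ccccc3)c3c2O[C@H](c2ccc(OCc4ccccc4)c(OCc4ccccc4)c2)[C@@H](OCc2ccccc2)C3)[C@@H]1OCc1ccccc1 | intermediate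
16 | (3R,4R)-3,5,7-tris(benzyloxy)-4-(PBC-8-yl)chroman-2-one (3,4-trans lactone) | O=C1Oc2cc(OCc3ccccc3)cc(OCc3ccccc3)c2[C@H](c2c(OCc3ccccc3)cc(OCc3ccccc3)c3c2O[C@H](c2ccc(OCc4ccccc4)c(OCc4ccccc4)c2)[C@@H](OCc2ccccc2)C3)[C@H]1OCc1ccccc1 | intermediate
17 | (2R,3R)-2-(benzyloxy)-3-[2,4-bis(benzyloxy)-6-hydroxyphenyl]-N-methoxy-N-methyl-3-(PBC-8-yl)propanamide | CON(C)C(=O)[C@H](OCc1ccccc1)[C@H](c1c(O)cc(OCc2ccccc2)cc1OCc1ccccc1)c1c(OCc2ccccc2)cc(OCc2ccccc2)c2c1O[C@H](c1ccc(OCc3ccccc3)c(OCc3ccccc3)c1)[C@@H](OCc1ccccc1)C2 | intermediate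
18 | 1-(benzyloxy)-4-bromobenzene | Brc1ccc(OCc2ccccc2)cc1 | starting material
19 | 4-(benzyloxy)phenylmagnesium bromide | Br[Mg]c1ccc(OCc2ccccc2)cc1 | intermediate
20 | (2R,3R)-2-(benzyloxy)-1-[4-(benzyloxy)phenyl]-3-[2,4-bis(benzyloxy)-6-hydroxyphenyl]-3-(PBC-8-yl)propan-1-one | O=C(c1ccc(OCc2ccccc2)cc1)[C@H](OCc1ccccc1)[C@H](c1c(O)cc(OCc2ccccc2)cc1OCc1ccccc1)c1c(OCc2ccccc2)cc(OCc2ccccc2)c2c1O[C@H](c1ccc(OCc3ccccc3)c(OCc3ccccc3)c1)[C@@H](OCc1ccccc1)C2 | intermediate
21 | (1S,2R,3R)-2-(benzyloxy)-1-[4-(benzyloxy)phenyl]-3-[2,4-bis(benzyloxy)-6-hydroxyphenyl]-3-(PBC-8-yl)propan-1-ol (1,2-anti) | O[C@@H](c1ccc(OCc2ccccc2)cc1)[C@H](OCc1ccccc1)[C@H](c1c(O)cc(OCc2ccccc2)cc1OCc1ccccc1)c1c(OCc2ccccc2)cc(OCc2ccccc2)c2c1O[C@H](c1ccc(OCc3ccccc3)c(OCc3ccccc3)c1)[C@@H](OCc1ccccc1)C2 | intermediate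
22 | (2R,3R,4R)-3,5,7-tris(benzyloxy)-2-[4-(benzyloxy)phenyl]-4-(PBC-8-yl)chromane (nona-O-benzyl gambiriin C) | C(c1ccccc1)Oc1ccc([C@H]2Oc3cc(OCc4ccccc4)cc(OCc4ccccc4)c3[C@H](c3c(OCc4ccccc4)cc(OCc4ccccc4)c4c3O[C@H](c3ccc(OCc5ccccc5)c(OCc5ccccc5)c3)[C@@H](OCc3ccccc3)C4)[C@H]2OCc2ccccc2)cc1 | intermediate
23 | gambiriin C as given, (2R,3R,4R)-2-(4-hydroxyphenyl)-4-[(2R,3S)-2-(3,4-dihydroxyphenyl)-3,5,7-trihydroxychroman-8-yl]chromane-3,5,7-triol | Oc1ccc([C@H]2Oc3cc(O)cc(O)c3[C@H](c3c(O)cc(O)c4c3O[C@H](c3ccc(O)c(O)c3)[C@@H](O)C4)[C@H]2O)cc1 | target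

**Step count and risks**

Total steps: 13. Longest linear sequence: 11 (steps 1–3 and 6–13, from (+)-catechin).

Steps most likely to fail:

Step 8. The methide carbon is flanked by two ortho substituents of ring D and is strongly donor-stabilised, so C–C bond formation may be slower than ketene dimerisation, or the catalyst may discriminate poorly between the two faces at C4. The fallback gives up catalyst control and uses the lower unit as a built-in resolving handle. It sets out from sulfone 11. The lithium enolate of methyl benzyloxyacetate (LDA, THF, −78 to 0 °C, 2.5 equiv) first deprotonates the phenol, which eliminates sulfinate to 13, and then adds to the methide carbon. This should give methyl 2-(benzyloxy)-3-[2,4-bis(benzyloxy)-6-hydroxyphenyl]-3-(PBC-8-yl)propanoate F1 as a diastereomer mixture. Catalytic DBU in toluene at 60 °C then closes the lactone with loss of methanol (the ortho-benzyloxy and C4-aryl groups favour closure) and equilibrates C3 to trans. The two trans lactones, 16 and (3S,4S)-3,5,7-tris(benzyloxy)-4-(PBC-8-yl)chroman-2-one F2, are diastereomers and are separated by chromatography. The route is rejoined at 16.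

Step 12. The oxyphosphonium sits on a 4-benzyloxybenzylic carbon and may ionise before displacement, which erodes the inversion at C2 and leads toward the 2,3-trans epimer. The fallback makes ring B electron-poor during ring closure and sets out from amide 17. 4-Iodophenyl pivalate F3 (from 4-iodophenol, pivaloyl chloride, Et3N) is converted by iodine–magnesium exchange (iPrMgCl·LiCl, THF, −30 °C) into 4-(pivaloyloxy)phenylmagnesium chloride F4. Addition of F4 to 17 should give (2R,3R)-2-(benzyloxy)-3-[2,4-bis(benzyloxy)-6-hydroxyphenyl]-1-[4-(pivaloyloxy)phenyl]-3-(PBC-8-yl)propan-1-one F5. Zn(BH4)2 reduction gives the anti (1S,2R,3R)-propan-1-ol F6, and Mitsunobu closure, now on a non-ionising benzylic centre, gives (2R,3R,4R)-3,5,7-tris(benzyloxy)-2-[4-(pivaloyloxy)phenyl]-4-(PBC-8-yl)chromane F7. Methanolysis (K2CO3, MeOH/THF) frees 4-[(2R,3R,4R)-3,5,7-tris(benzyloxy)-4-(PBC-8-yl)chroman-2-yl]phenol F8, and hydrogenolysis as in step 13 gives the target. The route is rejoined at 23.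

Step 10. The amide carbonyl is congested and sits next to a magnesium phenoxide, so addition may stall, and prolonged exposure to the basic reagent may enolise C3 and erode its configuration. The fallback uses the lactone itself as the acyl donor and sets out from lactone 16. 4-(Benzyloxy)phenyllithium F9 (from 18 and n-BuLi, THF, −78 °C) is added in slight excess to 16 at −78 °C and quenched cold. The lithium hemiketal alkoxide, held by the C3 benzyloxy group, should persist until quench and give ketone 20 directly, without passing through 17. The route is rejoined at 20.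

**Further compounds**

F1 | step 8 | methyl 2-(benzyloxy)-3-[2,4-bis(benzyloxy)-6-hydroxyphenyl]-3-(PBC-8-yl)propanoate, diastereomer mixture at C2 and C3 | COC(=O)C(OCc1ccccc1)C(c1c(O)cc(OCc2ccccc2)cc1OCc1ccccc1)c1c(OCc2ccccc2)cc(OCc2ccccc2)c2c1O[C@H](c1ccc(OCc3ccccc3)c(OCc3ccccc3)c1)[C@@H](OCc1ccccc1)C2
F2 | step 8 | (3S,4S)-3,5,7-tris(benzyloxy)-4-(PBC-8-yl)chroman-2-one | O=C1Oc2cc(OCc3ccccc3)cc(OCc3ccccc3)c2[C@@H](c2c(OCc3ccccc3)cc(OCc3ccccc3)c3c2O[C@H](c2ccc(OCc4ccccc4)c(OCc4ccccc4)c2)[C@@H](OCc2ccccc2)C3)[C@@H]1OCc1ccccc1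
F3 | step 12 | 4-iodophenyl pivalate | CC(C)(C)C(=O)Oc1ccc(I)cc1
F4 | step 12 | 4-(pivaloyloxy)phenylmagnesium chloride | CC(C)(C)C(=O)Oc1ccc([Mg]Cl)cc1
F5 | step 12 | (2R,3R)-2-(benzyloxy)-3-[2,4-bis(benzyloxy)-6-hydroxyphenyl]-1-[4-(pivaloyloxy)phenyl]-3-(PBC-8-yl)propan-1-one | O=C(c1ccc(OC(=O)C(C)(C)C)cc1)[C@H](OCc1ccccc1)[C@H](c1c(O)cc(OCc2ccccc2)cc1OCc1ccccc1)c1c(OCc2ccccc2)cc(OCc2ccccc2)c2c1O[C@H](c1ccc(OCc3ccccc3)c(OCc3ccccc3)c1)[C@@H](OCc1ccccc1)C2
F6 | step 12 | (1S,2R,3R)-2-(benzyloxy)-3-[2,4-bis(benzyloxy)-6-hydroxyphenyl]-1-[4-(pivaloyloxy)phenyl]-3-(PBC-8-yl)propan-1-ol | O[C@@H](c1ccc(OC(=O)C(C)(C)C)cc1)[C@H](OCc1ccccc1)[C@H](c1c(O)cc(OCc2ccccc2)cc1OCc1ccccc1)c1c(OCc2ccccc2)cc(OCc2ccccc2)c2c1O[C@H](c1ccc(OCc3ccccc3)c(OCc3ccccc3)c1)[C@@H](OCc1ccccc1)C2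
F7 | step 12 | (2R,3R,4R)-3,5,7-tris(benzyloxy)-2-[4-(pivaloyloxy)phenyl]-4-(PBC-8-yl)chromane | CC(C)(C)C(=O)Oc1ccc([C@H]2Oc3cc(OCc4ccccc4)cc(OCc4ccccc4)c3[C@H](c3c(OCc4ccccc4)cc(OCc4ccccc4)c4c3O[C@H](c3ccc(OCc5ccccc5)c(OCc5ccccc5)c3)[C@@H](OCc3ccccc3)C4)[C@H]2OCc2ccccc2)cc1
F8 | step 12 | 4-[(2R,3R,4R)-3,5,7-tris(benzyloxy)-4-(PBC-8-yl)chroman-2-yl]phenol | Oc1ccc([C@H]2Oc3cc(OCc4ccccc4)cc(OCc4ccccc4)c3[C@H](c3c(OCc4ccccc4)cc(OCc4ccccc4)c4c3O[C@H](c3ccc(OCc5ccccc5)c(OCc5ccccc5)c3)[C@@H](OCc3ccccc3)C4)[C@H]2OCc2ccccc2)cc1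
F9 | step 10 | 4-(benzyloxy)phenyllithium | [Li]c1ccc(OCc2ccccc2)cc1
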